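**Retrosynthetic overview**

- The two allylic C–O bonds that flank the trisubstituted alkene are cis to each other and trans to the cis-diol. They are traced back to an O–O bridge (singlet oxygen plus a cyclohexadiene) that is cleaved in the same flask; the acetate goes on last by opening a cyclic orthoacetate on the only cis-diol.
- The cyclohexadiene comes from a [3+3] annulation of a tartrate-derived three-carbon aldehyde–acetal with an α-silyl allylboronate. Allylboration joins the aldehyde carbon (later the CH(OH) next to the vinylic CH) to the allyl CH2 (later the vinylic CH). Vinylsilane closure joins the acetal carbon (later CH(OAc)) to the silicon-bearing carbon (later CH(OBz)).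
- Enabling feature: the cis O–C–C–O unit formed by the acetate-bearing ring carbon and its hydroxylated neighbour fits into a 1,3-dioxolane. The acetal-level carbon of that five-membered ring becomes a ring-bound oxocarbenium ion, so the carbocycle has to close cis-fused onto it.
- Ring order: dioxolane (from L-tartrate) → six-membered carbocycle (step 6) → peroxide bridge (step 8, made and cleaved) → dioxolane removed (step 11).

Key step: step 6

Remark: the acetal carbon of the tartrate-derived fragment and the carbinol carbon created in the key step are carried as epimer mixtures, and the allylboronate is racemic; all three centres are fixed or erased later.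

**Step 1**
Reactants: 1 dimethyl (4R,5R)-2,2-dimethyl-1,3-dioxolane-4,5-dicarboxylate (acetonide of dimethyl L-tartrate)
Product: 2 (4R,5R)-5-(methoxycarbonyl)-2,2-dimethyl-1,3-dioxolane-4-carboxylic acid
Conditions: KOH (1.0 equiv), MeOH, 0 → 23 °C; then aq. HCl
Reagents that add atoms: potassium hydroxide, [K+].[OH-]
Why: Mono-saponification of a symmetric diester, in which the first carboxylate formed slows hydroxide attack on the second ester; no stereocentre is touched.

**Step 2**
Reactants: 2 (4R,5R)-5-(methoxycarbonyl)-2,2-dimethyl-1,3-dioxolane-4-carboxylic acid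
Product: 3 methyl (4R)-5-methoxy-2,2-dimethyl-1,3-dioxolane-4-carboxylate (both epimers at the acetal carbon)
Conditions: undivided cell, graphite anode, Pt cathode, MeOH, Et3N (0.1 equiv), constant current, 0 °C
Reagents that add atoms: methanol, CO
Why: Hofer–Moest (non-Kolbe) anodic decarboxylation of an α-alkoxy acid should give a dioxolanyl oxocarbenium ion that methanol traps; the new acetal centre forms as a mixture and is fixed in step 6, the ester-bearing centre is untouched.

**Step 3**
Reactants: 3 methyl (4R)-5-methoxy-2,2-dimethyl-1,3-dioxolane-4-carboxylate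
Product: 4 (4S)-5-methoxy-2,2-dimethyl-1,3-dioxolane-4-carbaldehyde (both acetal epimers; used crude)
Conditions: i-Bu2AlH (1.05 equiv), CH2Cl2, −78 °C; aq. potassium sodium tartrate
Reagents that add atoms: none
Why: Partial reduction of an α-alkoxy ester with i-Bu2AlH should stop at the aluminium hemiacetal at −78 °C and release the aldehyde on work-up without epimerisation (the descriptor changes from R to S only because the priorities change).

**Step 4**
Reactants: 5 3-chloro-2-(chloromethyl)prop-1-ene (3 equiv)
Product: 6 2-(chloromethyl)prop-2-en-1-yl benzoate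
Conditions: PhCO2Na (1 equiv), NaI (cat.), DMF, 23 °C
Reagents that add atoms: sodium benzoate, [Na+].[O-]C(=O)c1ccccc1
Why: SN2 displacement of one allylic chloride by benzoate, with the excess of the symmetric dichloride suppressing the second substitution.

**Step 5**
Reactants: 6 2-(chloromethyl)prop-2-en-1-yl benzoate
Product: 7 racemic 2-{[dimethyl(phenyl)silyl](4,4,5,5-tetramethyl-1,3,2-dioxaborolan-2-yl)methyl}prop-2-en-1-yl benzoate
Conditions: PhMe2Si–B(pin) (1.1 equiv), LiN(i-Pr)2 (1.1 equiv), THF, −98 → 23 °C
Reagents that add atoms: 2-[dimethyl(phenyl)silyl]-4,4,5,5-tetramethyl-1,3,2-dioxaborolane, CC1(C)OB(OC1(C)C)[Si](C)(C)c1ccccc1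
Why: gem-Silylborylation of an α-chloroallyllithium (Matteson-type 1,2-metallate rearrangement): the carbenoid formed at the CH2Cl group is trapped at once by boron, and silicon then migrates from boron to carbon with loss of chloride; the new centre is racemic and is lost in step 6.

**Step 6 (key step)**
Reactants: 4 (4S)-5-methoxy-2,2-dimethyl-1,3-dioxolane-4-carbaldehyde; 7 racemic α-silyl allylboronate (1.2 equiv)
Product: 9 [(3aR,7aS)-7-hydroxy-2,2-dimethyl-3a,6,7,7a-tetrahydro-1,3-benzodioxol-5-yl]methyl benzoate (both carbinol epimers), via borate ester 8 (not isolated)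
Conditions: CH2Cl2, 4 Å MS, 23 °C; then TMSOTf (0.2 equiv), −78 → −20 °C; aq. NaHCO3
Reagents that add atoms: none
Why: The aldehyde of 4 and allylboronate 7 should combine through a closed six-membered chair transition state (carbonyl allylboration with an α-substituted allylboronate), which joins the aldehyde carbon to the CH2 terminus and leaves a vinylsilane with silicon cis to the new chain, because the α-silyl group sits axial next to the 2-substituent and the pinacol methyls. TMSOTf then ionises the methoxy acetal to a 1,3-dioxolan-4-ylium ion, which the vinylsilane attacks at its silicon-bearing carbon (vinylsilane-terminated oxocarbenium cyclisation is the closest known type); the tertiary β-silyl cation loses silicon as PhMe2SiOMe and regenerates a silyl triflate, so the acid is catalytic. The carbocycle closes in a 6-endo-trig mode with both alkene carbons inside the new ring. The new ring-fusion stereocentre is set by the five-membered ring, since the three-atom tether can reach the flat cation only from the face of its own attachment and the bicycle is therefore cis-fused; the carbinol centre is uncontrolled and is removed in step 7. The step needs the aldehyde to react before the acetal is ionised, which the order of addition secures (no Lewis acid is present during the allylboration), and it needs ipso attack instead of attack by the other alkene carbon, which the β-silicon effect and the tertiary cation secure.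

**Step 7**
Reactants: 9 bicyclic homoallylic alcohol (both carbinol epimers)
Product: 11 [(3aR,7aS)-2,2-dimethyl-3a,7a-dihydro-1,3-benzodioxol-5-yl]methyl benzoate, via mesylate 10 (not isolated)
Conditions: MsCl, Et3N, CH2Cl2, 0 °C; then DBU, 40 °C
Reagents that add atoms: none
Why: Sulfonylation followed by E2 elimination, in which DBU removes the more acidic allylic hydrogen so that both carbinol epimers converge on the conjugated ring diene; no stereocentre is made.

**Step 8**
Reactants: 11 cyclohexadiene acetonide
Product: 13 [(3aR,4S,7R,7aS)-4,7-dihydroxy-2,2-dimethyl-3a,4,7,7a-tetrahydro-1,3-benzodioxol-5-yl]methyl benzoate, via endoperoxide 12 (not isolated)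
Conditions: O2, tetraphenylporphyrin (cat.), visible light, CH2Cl2, −30 °C; then Zn, AcOH, 0 °C
Reagents that add atoms: dioxygen, O=O
Why: Singlet-oxygen [4+2] cycloaddition to the s-cis ring diene should occur on the face opposite the cis-fused acetonide, so both new C–O bonds are cis to each other and trans to the acetonide; Zn/AcOH then cleaves only the O–O bond.

**Step 9**
Reactants: 13 cis-1,4-diol
Product: 14 mono-TBS ether of 13 at the hydroxyl next to the vinylic CH
Conditions: TBSCl (1.05 equiv), imidazole, DMF, −20 °C
Reagents that add atoms: tert-butyldimethylsilyl chloride, CC(C)(C)[Si](C)(C)Cl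
Why: Site-selective silylation, since the hydroxyl flanked by the vinylic CH is the less hindered one while the other lies next to the alkene carbon that carries CH2OBz (allylic 1,2-strain).

**Step 10**
Reactants: 14 mono-TBS ether
Product: 15 benzoate of 14 at the remaining hydroxyl
Conditions: BzCl, pyridine, DMAP (cat.), CH2Cl2, 0 → 23 °C
Reagents that add atoms: benzoyl chloride, O=C(Cl)c1ccccc1
Why: DMAP-catalysed acylation of the only free hydroxyl; no stereocentre is affected.

**Step 11**
Reactants: 15 silyl ether dibenzoate
Product: 16 [(3R,4S,5S,6S)-6-(benzoyloxy)-3,4,5-trihydroxycyclohex-1-en-1-yl]methyl benzoate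
Conditions: TFA/H2O/CH2Cl2 (9:1:10), 0 °C
Reagents that add atoms: none
Why: Acid-catalysed hydrolysis should remove the isopropylidene acetal and the silyl ether in one operation while the esters stay, and the acidic medium disfavours acyl migration.

**Step 12**
Reactants: 16 triol dibenzoate
Product: 18 [(3R,4S,5S,6S)-5-acetoxy-6-(benzoyloxy)-3,4-dihydroxycyclohex-1-en-1-yl]methyl benzoate (target), via cyclic orthoacetate 17 (not isolated)
Conditions: MeC(OMe)3, CSA (cat.), MeCN, 23 °C; then AcOH/H2O (4:1), 23 °C
Reagents that add atoms: trimethyl orthoacetate, COC(C)(OC)OC; water, O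
Why: Orthoester method for monoacylation of a cis-diol: only the cis-vicinal pair should close to a five-membered orthoacetate, and its acid hydrolysis opens kinetically to the axial acetate and equatorial hydroxyl, the axial oxygen being the one next to the pseudoaxial allylic benzoate.

**Compound list**

1 | dimethyl (4R,5R)-2,2-dimethyl-1,3-dioxolane-4,5-dicarboxylate | COC(=O)[C@@H]1OC(C)(C)O[C@H]1C(=O)OC | starting material
2 | (4R,5R)-5-(methoxycarbonyl)-2,2-dimethyl-1,3-dioxolane-4-carboxylic acid | OC(=O)[C@@H]1OC(C)(C)O[C@H]1C(=O)OC | intermediate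
3 | methyl (4R)-5-methoxy-2,2-dimethyl-1,3-dioxolane-4-carboxylate (acetal epimers) | COC1OC(C)(C)O[C@H]1C(=O)OC | intermediate
4 | (4S)-5-methoxy-2,2-dimethyl-1,3-dioxolane-4-carbaldehyde (acetal epimers) | COC1OC(C)(C)O[C@H]1C=O | intermediate
5 | 3-chloro-2-(chloromethyl)prop-1-ene | C=C(CCl)CCl | starting material
6 | 2-(chloromethyl)prop-2-en-1-yl benzoate | C=C(CCl)COC(=O)c1ccccc1 | intermediate
7 | racemic 2-{[dimethyl(phenyl)silyl](4,4,5,5-tetramethyl-1,3,2-dioxaborolan-2-yl)methyl}prop-2-en-1-yl benzoate | C=C(COC(=O)c1ccccc1)C([Si](C)(C)c1ccccc1)B1OC(C)(C)C(C)(C)O1 | intermediate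
8 | pinacol borate of the homoallylic alcohol from 4 and 7; vinylsilane with silicon cis to the CH2 that leads to the carbinol | COC1OC(C)(C)O[C@H]1C(OB2OC(C)(C)C(C)(C)O2)C/C(COC(=O)c2ccccc2)=C\[Si](C)(C)c1ccccc1 | intermediate (not isolated)
9 | [(3aR,7aS)-7-hydroxy-2,2-dimethyl-3a,6,7,7a-tetrahydro-1,3-benzodioxol-5-yl]methyl benzoate (carbinol epimers) | CC1(C)O[C@@H]2C=C(COC(=O)c3ccccc3)CC(O)[C@@H]2O1 | intermediate
10 | methanesulfonate of 9 | CC1(C)O[C@@H]2C=C(COC(=O)c3ccccc3)CC(OS(C)(=O)=O)[C@@H]2O1 | intermediate (not isolated)
11 | [(3aR,7aS)-2,2-dimethyl-3a,7a-dihydro-1,3-benzodioxol-5-yl]methyl benzoate | CC1(C)O[C@@H]2C=C(COC(=O)c3ccccc3)C=C[C@@H]2O1 | intermediate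
12 | endoperoxide of 11, O–O bridge across the diene termini on the face opposite the acetonide | CC1(C)O[C@@H]2[C@H]3OO[C@H](C=C3COC(=O)c3ccccc3)[C@@H]2O1 | intermediate (not isolated)
13 | [(3aR,4S,7R,7aS)-4,7-dihydroxy-2,2-dimethyl-3a,4,7,7a-tetrahydro-1,3-benzodioxol-5-yl]methyl benzoate | CC1(C)O[C@@H]2[C@@H](O)C(COC(=O)c3ccccc3)=C[C@@H](O)[C@@H]2O1 | intermediate
14 | 13 with a TBS ether on the hydroxyl next to the vinylic CH | CC1(C)O[C@@H]2[C@@H](O)C(COC(=O)c3ccccc3)=C[C@@H](O[Si](C)(C)C(C)(C)C)[C@@H]2O1 | intermediate
15 | 14 with a benzoate on the remaining ring hydroxyl | CC1(C)O[C@@H]2[C@@H](OC(=O)c3ccccc3)C(COC(=O)c3ccccc3)=C[C@@H](O[Si](C)(C)C(C)(C)C)[C@@H]2O1 | intermediate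
16 | [(3R,4S,5S,6S)-6-(benzoyloxy)-3,4,5-trihydroxycyclohex-1-en-1-yl]methyl benzoate | O[C@H]1[C@@H](O)[C@H](O)C=C(COC(=O)c2ccccc2)[C@@H]1OC(=O)c1ccccc1 | intermediate
17 | cyclic methyl orthoacetate of 16 across the cis-diol | COC1(C)O[C@@H]2[C@@H](OC(=O)c3ccccc3)C(COC(=O)c3ccccc3)=C[C@@H](O)[C@@H]2O1 | intermediate (not isolated)
18 | [(3R,4S,5S,6S)-5-acetoxy-6-(benzoyloxy)-3,4-dihydroxycyclohex-1-en-1-yl]methyl benzoate | CC(=O)O[C@H]1[C@@H](O)[C@H](O)C=C(COC(=O)c2ccccc2)[C@@H]1OC(=O)c1ccccc1 | target

**Step count and risks**

Total step count: 12. Longest linear sequence: 10 steps (from 1 through steps 1–3 and 6–12).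

Steps most likely to fail:

Step 6. The ring closure may lose out to proton loss from the dioxolanyl cation (elimination to a dioxole), or the allylboration may place silicon trans to the new chain, which makes ipso closure geometrically impossible. Fallback: the two bonds are made in separate steps and the ring is closed with reversed polarity by an intramolecular Nozaki–Hiyama–Kishi reaction. It sets out from 4 and 7 and returns at 9. Allylboration alone (CH2Cl2, 23 °C; aq. NaHCO3) should give the homoallylic alcohol F1. N-Iodosuccinimide in MeCN should exchange silicon for iodine with retention of alkene geometry to give the vinyl iodide F2. Aqueous trifluoroacetic acid should hydrolyse the isopropylidene and methyl acetals to the dihydroxy aldehyde F3. CrCl2 with NiCl2 (cat.) in DMF should close the six-membered ring to the cyclohexene triol F4, with Felkin-type addition expected to place the new hydroxyl cis to its neighbour. 2,2-Dimethoxypropane with CSA should then tie the cis-diol and give 9.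

Step 9. The silylation may not discriminate between the two secondary allylic hydroxyls. Fallback: the hindered secondary hydroxyl is masked together with the primary one in a temporary six-membered boronate ring. It sets out from 13 and returns at 15. K2CO3 in MeOH should remove the primary benzoate to give the triol F5. PhB(OH)2 in toluene with azeotropic removal of water should give the cyclic phenylboronate F6 across the 1,3-diol. TBSCl with imidazole should silylate the only free hydroxyl to give the silyl ether F7. Hydrolysis of the boronate in aqueous acetone should free the diol F8. BzCl (2.2 equiv), pyridine and DMAP should then benzoylate both hydroxyls and give 15.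

Step 12. The orthoester may open toward the wrong oxygen, or the acetyl group may migrate between the cis-vicinal oxygens during work-up. Fallback: the acetate is put on directly after the trans-diol has been blocked. It sets out from 16 and returns at 18. Butane-2,3-dione, CH(OMe)3 and CSA in MeOH should protect only the trans-diequatorial diol as the butane-2,3-diacetal F9, leaving the axial hydroxyl free. Ac2O, pyridine and DMAP should give the acetate F10. TFA/H2O should remove the diacetal and give 18.

**Further compounds**

F1 | step 6 | homoallylic alcohol from 4 and 7 (vinylsilane, silicon cis to the chain CH2; carbinol and acetal epimers) | COC1OC(C)(C)O[C@H]1C(O)C/C(COC(=O)c1ccccc1)=C\[Si](C)(C)c1ccccc1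
F2 | step 6 | vinyl iodide corresponding to F1 | COC1OC(C)(C)O[C@H]1C(O)C/C(COC(=O)c1ccccc1)=C\I
F3 | step 6 | (2S)-2,3-dihydroxy aldehyde bearing the vinyl iodide (carbinol epimers) | O=C[C@@H](O)C(O)C/C(COC(=O)c1ccccc1)=C\I
F4 | step 6 | cyclohexene triol, cis-diol next to the alkene CH (carbinol epimers) | O[C@@H]1C=C(COC(=O)c2ccccc2)CC(O)[C@@H]1O
F5 | step 9 | triol from 13 after removal of the primary benzoate | CC1(C)O[C@@H]2[C@@H](O)C(CO)=C[C@@H](O)[C@@H]2O1
F6 | step 9 | cyclic phenylboronate of F5 across the primary and the adjacent secondary hydroxyl | CC1(C)O[C@@H]2[C@H]3OB(c4ccccc4)OCC3=C[C@@H](O)[C@@H]2O1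
F7 | step 9 | TBS ether of F6 | CC1(C)O[C@@H]2[C@H]3OB(c4ccccc4)OCC3=C[C@@H](O[Si](C)(C)C(C)(C)C)[C@@H]2O1
F8 | step 9 | diol from F7 after removal of the boronate | CC1(C)O[C@@H]2[C@@H](O)C(CO)=C[C@@H](O[Si](C)(C)C(C)(C)C)[C@@H]2O1
F9 | step 12 | butane-2,3-diacetal of 16 on the trans-diol | O[C@H]1[C@H]2OC(C)(OC)C(C)(OC)O[C@@H]2C=C(COC(=O)c2ccccc2)[C@@H]1OC(=O)c1ccccc1
F10 | step 12 | acetate of F9 | CC(=O)O[C@H]1[C@H]2OC(C)(OC)C(C)(OC)O[C@@H]2C=C(COC(=O)c2ccccc2)[C@@H]1OC(=O)c1ccccc1
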